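The 14-membered carbocycle is disconnected at the bond between the acetoxy-bearing ring carbon C10 and the vinylic CH C11 (cembrane numbering, C1 = ring carbon carrying the 2-acetoxypropan-2-yl group). This allylic carbinol, C10(O)–C11H=C12(Me), is the retron of an alkenyl–aldehyde addition. An intramolecular Nozaki–Hiyama–Kishi reaction therefore forms the C10–C11 bond, closes the macrocycle and sets the C10 stereocentre in one ligand-controlled operation. The precursor is an acyclic (E)-iodoalkene/β,γ-epoxy aldehyde that already carries the C7–C8 epoxide, the (Z)-C3=C4 alkene from neryl acetate, the tertiary acetate and the C1 stereocentre from an Evans alkylation.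

Key step: step 14

Assumption: the sense of induction of the two chiral ligands (bishydroxamic acid in step 12, sulfonamide–oxazoline in step 14) is taken from the usual empirical models; the enantiomer written is the one expected to give the required configuration, and the antipodal ligand would be used if a model reaction shows the opposite sense.

Step 1
Reactants: 1 hex-5-yn-1-ol
Product: 3 (E)-6-iodo-5-methylhex-5-en-1-ol, via alkenylalane 2 (not isolated)
Conditions: Me3Al (3 equiv), Cp2ZrCl2 (0.25 equiv), CH2Cl2, 0 °C to rt; then I2, THF, −30 to 0 °C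
Reagents that add atoms: trimethylaluminium C[Al](C)C; iodine [I][I]
Why: Zirconium-catalysed Negishi carboalumination adds methyl and aluminium syn across the terminal alkyne with aluminium on the terminal carbon, and iodinolysis with retention fixes the (E)-2-methyl-1-iodoalkene geometry.

Step 2
Reactants: 3 (E)-6-iodo-5-methylhex-5-en-1-ol
Product: 4 (E)-6-iodo-5-methylhex-5-enoic acid
Conditions: TEMPO (0.2 equiv), PhI(OAc)2 (2.2 equiv), MeCN/H2O 1:1, rt
Reagents that add atoms: water O
Why: The oxoammonium (TEMPO/PhI(OAc)2) oxidation in aqueous acetonitrile takes the primary alcohol through the aldehyde hydrate to the acid and leaves the iodoalkene untouched.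

Step 3
Reactants: 4 (E)-6-iodo-5-methylhex-5-enoic acid; 5 (S)-4-benzyloxazolidin-2-one
Product: 6 (S)-4-benzyl-3-[(E)-6-iodo-5-methylhex-5-enoyl]oxazolidin-2-one
Conditions: DCC (1.1 equiv), DMAP (0.1 equiv), CH2Cl2, 0 °C to rt
Reagents that add atoms: none
Why: Carbodiimide activation with DMAP catalysis (Steglich-type N-acylation) attaches the acid to the oxazolidinone nitrogen, installing the Evans auxiliary without affecting the iodoalkene.

Step 4
Reactants: 7 neryl acetate [(Z)-3,7-dimethylocta-2,6-dien-1-yl acetate]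
Product: 8 (2Z,6E)-3,7-dimethyl-8-oxoocta-2,6-dien-1-yl acetate
Conditions: SeO2 (1.2 equiv), 1,4-dioxane, 80 °C
Reagents that add atoms: selenium dioxide O=[Se]=O
Why: SeO2 allylic oxidation (ene reaction then [2,3]-sigmatropic shift) attacks the (E)-methyl group of the electron-rich distal trisubstituted alkene, the proximal alkene being deactivated by the allylic acetate, and gives the (E)-enal.

Step 5
Reactants: 8 (2Z,6E)-3,7-dimethyl-8-oxoocta-2,6-dien-1-yl acetate
Product: 9 (2Z,6E)-3,7-dimethylnona-2,6,8-trien-1-yl acetate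
Conditions: Ph3PCH3Br (1.2 equiv), KOtBu (1.15 equiv), THF, 0 °C; then 8, −78 to 0 °C
Reagents that add atoms: methyltriphenylphosphonium bromide C[P+](c1ccccc1)(c1ccccc1)c1ccccc1.[Br-]
Why: Wittig methylenation of the non-enolisable enal by the unstabilised ylide is much faster than attack on the acetate and creates the terminal vinyl group of a 1,3-diene without touching either trisubstituted alkene geometry.

Step 6
Reactants: 9 (2Z,6E)-3,7-dimethylnona-2,6,8-trien-1-yl acetate
Product: 10 (2Z,6E)-3,7-dimethylnona-2,6,8-trien-1-ol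
Conditions: K2CO3 (0.2 equiv), MeOH, 0 °C to rt
Reagents that add atoms: none
Why: Carbonate-catalysed transesterification with methanol cleaves the primary allylic acetate under conditions that leave the diene and the Z-alkene unchanged.

Step 7
Reactants: 10 (2Z,6E)-3,7-dimethylnona-2,6,8-trien-1-ol
Product: 11 (3E,7Z)-9-bromo-3,7-dimethylnona-1,3,7-triene
Conditions: CBr4 (1.2 equiv), PPh3 (1.25 equiv), CH2Cl2, −20 to 0 °C; used directly
Reagents that add atoms: tetrabromomethane BrC(Br)(Br)Br
Why: The Appel reaction converts the primary allylic alcohol into the bromide by SN2 displacement of the oxyphosphonium group at low temperature, which keeps the Z geometry and avoids allylic transposition.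

Step 8
Reactants: 6 (S)-4-benzyl-3-[(E)-6-iodo-5-methylhex-5-enoyl]oxazolidin-2-one; 11 (3E,7Z)-9-bromo-3,7-dimethylnona-1,3,7-triene
Product: 13 (S)-4-benzyl-3-[(2R,4Z,8E)-2-[(E)-4-iodo-3-methylbut-3-en-1-yl]-5,9-dimethylundeca-4,8,10-trienoyl]oxazolidin-2-one, via sodium enolate 12 (not isolated)
Conditions: NaN(SiMe3)2 (1.1 equiv), THF, −78 °C; then 11 (1.2 equiv), −78 to −30 °C
Reagents that add atoms: none
Why: Evans asymmetric alkylation: the chelated sodium Z-enolate is shielded on one face by the benzyl group, so the allylic bromide is attacked in an SN2 fashion from the opposite face, which sets the 2R stereocentre and keeps the Z-alkene of the electrophile.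

Step 9
Reactants: 13 (S)-4-benzyl-3-[(2R,4Z,8E)-2-[(E)-4-iodo-3-methylbut-3-en-1-yl]-5,9-dimethylundeca-4,8,10-trienoyl]oxazolidin-2-one
Product: 14 methyl (2R,4Z,8E)-2-[(E)-4-iodo-3-methylbut-3-en-1-yl]-5,9-dimethylundeca-4,8,10-trienoate
Conditions: MeMgBr (3 equiv) added to MeOH at 0 °C to form MeOMgBr; then 13 in CH2Cl2, 0 °C to rt
Reagents that add atoms: methanol (delivered as MeOMgBr) CO
Why: Methoxymagnesium bromide transesterifies the chelated exocyclic imide carbonyl under mild, weakly basic conditions, releasing the auxiliary and giving the methyl ester without epimerising the α-stereocentre.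

Step 10
Reactants: 14 methyl (2R,4Z,8E)-2-[(E)-4-iodo-3-methylbut-3-en-1-yl]-5,9-dimethylundeca-4,8,10-trienoate
Product: 17 (3R,5Z,9E)-3-[(E)-4-iodo-3-methylbut-3-en-1-yl]-2,6,10-trimethyldodeca-5,9,11-trien-2-yl acetate, via methyl ketone 15 (not isolated), via bromomagnesium alkoxide 16 (not isolated)
Conditions: MeMgBr (4 equiv), THF, −20 to 0 °C; then Ac2O (8 equiv), DMAP (0.2 equiv), 0 °C to rt
Reagents that add atoms: methylmagnesium bromide C[Mg]Br; acetic anhydride CC(=O)OC(C)=O
Why: Double Grignard addition to the ester via the methyl ketone gives the tertiary magnesium alkoxide, which is O-acetylated in the same flask by acetic anhydride (DMAP catalysis), the α-stereocentre being untouched because addition outruns enolisation.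

Step 11
Reactants: 17 (3R,5Z,9E)-3-[(E)-4-iodo-3-methylbut-3-en-1-yl]-2,6,10-trimethyldodeca-5,9,11-trien-2-yl acetate
Product: 19 (3R,5Z,9E)-12-hydroxy-3-[(E)-4-iodo-3-methylbut-3-en-1-yl]-2,6,10-trimethyldodeca-5,9-dien-2-yl acetate, via alkylborane 18 (not isolated)
Conditions: 9-BBN (1.5 equiv), THF, 0 °C to rt; then NaBO3·4H2O, THF/H2O, rt
Reagents that add atoms: sodium perborate [Na+].[O-]OB=O
Why: Hydroboration with the bulky 9-BBN is selective for the monosubstituted terminal alkene of the diene and places boron on the terminal carbon (anti-Markovnikov), and perborate oxidation gives the primary homoallylic alcohol while sparing the acetate, the iodoalkene and the trisubstituted alkenes.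

Step 12
Reactants: 19 (3R,5Z,9E)-12-hydroxy-3-[(E)-4-iodo-3-methylbut-3-en-1-yl]-2,6,10-trimethyldodeca-5,9-dien-2-yl acetate
Product: 20 (3R,5Z)-8-[(2R,3R)-3-(2-hydroxyethyl)-3-methyloxiran-2-yl]-3-[(E)-4-iodo-3-methylbut-3-en-1-yl]-2,6-dimethyloct-5-en-2-yl acetate
Conditions: VO(OiPr)3 (2 mol %), C2-symmetric bishydroxamic acid ligand from (R,R)-cyclohexane-1,2-diamine (N,N'-dihydroxy-N,N'-bis(triarylacetyl), 4 mol %), cumene hydroperoxide (1.5 equiv), toluene, rt
Reagents that add atoms: cumene hydroperoxide CC(C)(OO)c1ccccc1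
Why: Hydroxyl-directed, vanadium-catalysed asymmetric epoxidation of a homoallylic alcohol: the alkoxide-bound vanadium alkylperoxide delivers oxygen only to the homoallylic C=C, the chiral bishydroxamic acid ligand selects the alkene face, and syn addition to the E-alkene gives the trans (R,R)-epoxide.

Step 13
Reactants: 20 (3R,5Z)-8-[(2R,3R)-3-(2-hydroxyethyl)-3-methyloxiran-2-yl]-3-[(E)-4-iodo-3-methylbut-3-en-1-yl]-2,6-dimethyloct-5-en-2-yl acetate
Product: 21 (3R,5Z)-3-[(E)-4-iodo-3-methylbut-3-en-1-yl]-2,6-dimethyl-8-[(2R,3R)-3-methyl-3-(2-oxoethyl)oxiran-2-yl]oct-5-en-2-yl acetate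
Conditions: Dess–Martin periodinane (1.3 equiv), pyridine (5 equiv), CH2Cl2, 0 °C; crude aldehyde used at once
Reagents that add atoms: none
Why: Dess–Martin oxidation buffered with pyridine converts the primary alcohol into the aldehyde under non-acidic, weakly basic conditions that avoid β-elimination or opening of the adjacent epoxide.

Step 14
Reactants: 21 (3R,5Z)-3-[(E)-4-iodo-3-methylbut-3-en-1-yl]-2,6-dimethyl-8-[(2R,3R)-3-methyl-3-(2-oxoethyl)oxiran-2-yl]oct-5-en-2-yl acetate
Product: 22 (1R,3Z,7R,8R,10R,11E)-7,8-epoxy-10-hydroxycembra-3,11-dien-15-yl acetate (14-membered ring, free C10 alcohol)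
Conditions: CrCl2 (6 equiv), (S)-N-[2-(4-isopropyl-4,5-dihydrooxazol-2-yl)-6-methylphenyl]methanesulfonamide (6.6 equiv), Et3N (6.6 equiv), THF, rt, 1 h; NiCl2 (0.3 equiv); then 21 by syringe pump over 12 h (final ca. 2 mM), rt; aqueous ethylenediamine work-up
Reagents that add atoms: none
Why: Nozaki–Hiyama–Kishi reaction: zerovalent nickel (formed from NiCl2 by CrCl2) inserts into the alkenyl C–I bond, transmetalation gives an alkenyl trivalent chromium species that adds to the aldehyde, and the chromium alkoxide is hydrolysed on work-up. The closest known reaction type is the intramolecular iodoalkene–aldehyde NHK macrocyclisation used for medium and large carbocycles, here run with a stoichiometric chiral sulfonamide–oxazoline chromium complex. The 14-membered ring closes in a 14-exo-trig mode at high dilution. The new C10 carbinol stereocentre is set by the chiral ligand on chromium (reagent control), possibly assisted by chelation of chromium between the aldehyde and epoxide oxygens. The step needs retention of the E geometry (the nickel/chromium sequence is stereoretentive for trisubstituted iodoalkenes), chemoselectivity for the aldehyde over the tertiary acetate and the epoxide (alkenylchromium reagents add only to aldehydes), and cyclisation over oligomerisation (slow addition).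

Step 15
Reactants: 22 (1R,3Z,7R,8R,10R,11E)-7,8-epoxy-10-hydroxycembra-3,11-dien-15-yl acetate
Product: 23 (1R,3Z,7R,8R,10R,11E)-7,8-epoxycembra-3,11-diene-10,15-diyl diacetate (target)
Conditions: Ac2O (3 equiv), DMAP (0.1 equiv), Et3N (4 equiv), CH2Cl2, 0 °C to rt
Reagents that add atoms: acetic anhydride CC(=O)OC(C)=O
Why: DMAP-catalysed acylation of the secondary allylic alcohol with acetic anhydride proceeds at oxygen with retention at the carbinol carbon and gives the target diacetate.

Compound list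
1 | hex-5-yn-1-ol | C#CCCCCO | starting material
2 | [(E)-6-(dimethylalumanyloxy)-2-methylhex-1-en-1-yl]dimethylalumane (alkenylalane) | C[Al](C)/C=C(\C)CCCCO[Al](C)C | intermediate (not isolated)
3 | (E)-6-iodo-5-methylhex-5-en-1-ol | OCCCC/C(C)=C/I | intermediate
4 | (E)-6-iodo-5-methylhex-5-enoic acid | OC(=O)CCC/C(C)=C/I | intermediate
5 | (S)-4-benzyloxazolidin-2-one | O=C1N[C@@H](Cc2ccccc2)CO1 | starting material
6 | (S)-4-benzyl-3-[(E)-6-iodo-5-methylhex-5-enoyl]oxazolidin-2-one | O=C(CCC/C(C)=C/I)N1[C@@H](Cc2ccccc2)COC1=O | intermediate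
7 | neryl acetate, (Z)-3,7-dimethylocta-2,6-dien-1-yl acetate | CC(C)=CCC/C(C)=C\COC(C)=O | starting material
8 | (2Z,6E)-3,7-dimethyl-8-oxoocta-2,6-dien-1-yl acetate | O=C/C(C)=C/CC/C(C)=C\COC(C)=O | intermediate
9 | (2Z,6E)-3,7-dimethylnona-2,6,8-trien-1-yl acetate | C=C/C(C)=C/CC/C(C)=C\COC(C)=O | intermediate
10 | (2Z,6E)-3,7-dimethylnona-2,6,8-trien-1-ol | C=C/C(C)=C/CC/C(C)=C\CO | intermediate
11 | (3E,7Z)-9-bromo-3,7-dimethylnona-1,3,7-triene | C=C/C(C)=C/CC/C(C)=C\CBr | intermediate
12 | sodium (Z)-enolate of imide 6 | [Na+].[O-]/C(=C\CC/C(C)=C/I)N1[C@@H](Cc2ccccc2)COC1=O | intermediate (not isolated)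
13 | (S)-4-benzyl-3-[(2R,4Z,8E)-2-[(E)-4-iodo-3-methylbut-3-en-1-yl]-5,9-dimethylundeca-4,8,10-trienoyl]oxazolidin-2-one | O=C([C@H](CC/C(C)=C/I)C/C=C(/C)CC/C=C(\C)C=C)N1[C@@H](Cc2ccccc2)COC1=O | intermediate
14 | methyl (2R,4Z,8E)-2-[(E)-4-iodo-3-methylbut-3-en-1-yl]-5,9-dimethylundeca-4,8,10-trienoate | COC(=O)[C@H](CC/C(C)=C/I)C/C=C(/C)CC/C=C(\C)C=C | intermediate
15 | (3R,5Z,9E)-3-[(E)-4-iodo-3-methylbut-3-en-1-yl]-6,10-dimethyldodeca-5,9,11-trien-2-one (methyl ketone) | CC(=O)[C@H](CC/C(C)=C/I)C/C=C(/C)CC/C=C(\C)C=C | intermediate (not isolated)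
16 | bromomagnesium (3R,5Z,9E)-3-[(E)-4-iodo-3-methylbut-3-en-1-yl]-2,6,10-trimethyldodeca-5,9,11-trien-2-olate | CC(C)(O[Mg]Br)[C@H](CC/C(C)=C/I)C/C=C(/C)CC/C=C(\C)C=C | intermediate (not isolated)
17 | (3R,5Z,9E)-3-[(E)-4-iodo-3-methylbut-3-en-1-yl]-2,6,10-trimethyldodeca-5,9,11-trien-2-yl acetate | CC(=O)OC(C)(C)[C@H](CC/C(C)=C/I)C/C=C(/C)CC/C=C(\C)C=C | intermediate
18 | B-alkyl-9-borabicyclo[3.3.1]nonane from terminal hydroboration of 17 (boron on C12) | CC(=O)OC(C)(C)[C@H](CC/C(C)=C/I)C/C=C(/C)CC/C=C(\C)CCB1C2CCCC1CCC2 | intermediate (not isolated)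
19 | (3R,5Z,9E)-12-hydroxy-3-[(E)-4-iodo-3-methylbut-3-en-1-yl]-2,6,10-trimethyldodeca-5,9-dien-2-yl acetate | CC(=O)OC(C)(C)[C@H](CC/C(C)=C/I)C/C=C(/C)CC/C=C(\C)CCO | intermediate
20 | (3R,5Z)-8-[(2R,3R)-3-(2-hydroxyethyl)-3-methyloxiran-2-yl]-3-[(E)-4-iodo-3-methylbut-3-en-1-yl]-2,6-dimethyloct-5-en-2-yl acetate | CC(=O)OC(C)(C)[C@H](CC/C(C)=C/I)C/C=C(/C)CC[C@H]1O[C@]1(C)CCO | intermediate
21 | (3R,5Z)-3-[(E)-4-iodo-3-methylbut-3-en-1-yl]-2,6-dimethyl-8-[(2R,3R)-3-methyl-3-(2-oxoethyl)oxiran-2-yl]oct-5-en-2-yl acetate | CC(=O)OC(C)(C)[C@H](CC/C(C)=C/I)C/C=C(/C)CC[C@H]1O[C@]1(C)CC=O | intermediate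
22 | (1R,3Z,7R,8R,10R,11E)-7,8-epoxy-10-hydroxycembra-3,11-dien-15-yl acetate | O[C@H]1/C=C(\C)CC[C@@H](C(C)(C)OC(C)=O)C/C=C(/C)CC[C@H]2O[C@]2(C)C1 | intermediate
23 | (1R,3Z,7R,8R,10R,11E)-7,8-epoxycembra-3,11-diene-10,15-diyl diacetate | CC(=O)O[C@H]1/C=C(\C)CC[C@@H](C(C)(C)OC(C)=O)C/C=C(/C)CC[C@H]2O[C@]2(C)C1 | target

Total step count: 15
Longest linear sequence: 12 steps (steps 4–7, then 8–15, from neryl acetate); the other branch (steps 1–3) joins at step 8.

Steps most likely to fail

Step 14 (key step). Facial discrimination at the aldehyde may be poor if ligand and substrate preferences oppose each other. The chromium Lewis acid may also open or β-eliminate the epoxide next to the aldehyde. The fallback for the stereochemical problem sets out from 22 obtained as a mixture of C10 epimers and returns to 22. The mixture would be oxidised with MnO2 (CH2Cl2, rt) to the macrocyclic enone (1R,3Z,7R,8R,11E)-7,8-epoxy-10-oxocembra-3,11-dien-15-yl acetate F1. A Corey–Bakshi–Shibata reduction ((S)-2-methyl-CBS-oxazaborolidine, catecholborane, toluene, −78 °C) should then deliver hydride under reagent control, so that both epimers converge on the (10R)-alcohol 22.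

Step 12. The catalyst may not control the alkene face well enough on this trisubstituted homoallylic alcohol, and the 3,4-epoxy alcohol may cyclise to a tetrahydrofuran on the Lewis-acidic metal. The fallback moves the epoxidation to an early, reagent-controlled Shi epoxidation; it sets out from 9 and returns at 20.
- Hydroboration/oxidation of 9 (9-BBN; NaBO3) should give (2Z,6E)-9-hydroxy-3,7-dimethylnona-2,6-dien-1-yl acetate F2.
- Silylation (TBSCl, imidazole, DMF) gives (2Z,6E)-9-(tert-butyldimethylsilyloxy)-3,7-dimethylnona-2,6-dien-1-yl acetate F3.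
- Shi epoxidation (D-fructose-derived ketone catalyst, chosen by the spiro transition-state model; KHSO5, K2CO3 buffer, MeCN/dimethoxymethane/H2O, 0 °C) should epoxidise only the C6=C7 alkene, because the C2=C3 alkene is deactivated by the allylic acetate. This gives (Z)-5-[(2R,3R)-3-[2-(tert-butyldimethylsilyloxy)ethyl]-3-methyloxiran-2-yl]-3-methylpent-2-en-1-yl acetate F4.
- Methanolysis (K2CO3, MeOH) gives (Z)-5-[(2R,3R)-3-[2-(tert-butyldimethylsilyloxy)ethyl]-3-methyloxiran-2-yl]-3-methylpent-2-en-1-ol F5.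
- Appel bromination (CBr4, PPh3, −20 °C) gives tert-butyl{2-[(2R,3R)-3-[(Z)-5-bromo-3-methylpent-3-en-1-yl]-2-methyloxiran-2-yl]ethoxy}dimethylsilane F6.
- Evans alkylation of 6 with F6 (NaN(SiMe3)2, THF, −78 °C) gives the (2R)-alkylated epoxy silyl ether imide F7.
- MeOMgBr/MeOH gives the corresponding methyl ester F8.
- MeMgBr then Ac2O/DMAP gives the tertiary acetate silyl ether F9.
- Desilylation with tetrabutylammonium fluoride buffered with AcOH (THF, 0 °C) returns 20.

Step 10. O-acylation of the hindered tertiary magnesium alkoxide may be incomplete, or elimination may occur in the one-pot procedure. The fallback separates the two events; it sets out from 14 and returns at 17. Addition of MeMgBr to 14 followed by an aqueous NH4Cl quench gives the isolated tertiary alcohol (3R,5Z,9E)-3-[(E)-4-iodo-3-methylbut-3-en-1-yl]-2,6,10-trimethyldodeca-5,9,11-trien-2-ol F10. The neutral alcohol is then acetylated by nucleophilic catalysis (Ac2O, DMAP, Et3N, CH2Cl2, 40 °C) to give 17.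

Further compounds
F1 | step 14 | (1R,3Z,7R,8R,11E)-7,8-epoxy-10-oxocembra-3,11-dien-15-yl acetate | O=C1/C=C(\C)CC[C@@H](C(C)(C)OC(C)=O)C/C=C(/C)CC[C@H]2O[C@]2(C)C1
F2 | step 12 | (2Z,6E)-9-hydroxy-3,7-dimethylnona-2,6-dien-1-yl acetate | OCC/C(C)=C/CC/C(C)=C\COC(C)=O
F3 | step 12 | (2Z,6E)-9-(tert-butyldimethylsilyloxy)-3,7-dimethylnona-2,6-dien-1-yl acetate | CC(C)(C)[Si](C)(C)OCC/C(C)=C/CC/C(C)=C\COC(C)=O
F4 | step 12 | (Z)-5-[(2R,3R)-3-[2-(tert-butyldimethylsilyloxy)ethyl]-3-methyloxiran-2-yl]-3-methylpent-2-en-1-yl acetate | CC(=O)OC/C=C(/C)CC[C@H]1O[C@]1(C)CCO[Si](C)(C)C(C)(C)C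
F5 | step 12 | (Z)-5-[(2R,3R)-3-[2-(tert-butyldimethylsilyloxy)ethyl]-3-methyloxiran-2-yl]-3-methylpent-2-en-1-ol | OC/C=C(/C)CC[C@H]1O[C@]1(C)CCO[Si](C)(C)C(C)(C)C
F6 | step 12 | tert-butyl{2-[(2R,3R)-3-[(Z)-5-bromo-3-methylpent-3-en-1-yl]-2-methyloxiran-2-yl]ethoxy}dimethylsilane | BrC/C=C(/C)CC[C@H]1O[C@]1(C)CCO[Si](C)(C)C(C)(C)C
F7 | step 12 | (S)-4-benzyl-3-[(2R,4Z)-7-[(2R,3R)-3-[2-(tert-butyldimethylsilyloxy)ethyl]-3-methyloxiran-2-yl]-2-[(E)-4-iodo-3-methylbut-3-en-1-yl]-5-methylhept-4-enoyl]oxazolidin-2-one | O=C([C@H](CC/C(C)=C/I)C/C=C(/C)CC[C@H]1O[C@]1(C)CCO[Si](C)(C)C(C)(C)C)N1[C@@H](Cc2ccccc2)COC1=O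
F8 | step 12 | methyl (2R,4Z)-7-[(2R,3R)-3-[2-(tert-butyldimethylsilyloxy)ethyl]-3-methyloxiran-2-yl]-2-[(E)-4-iodo-3-methylbut-3-en-1-yl]-5-methylhept-4-enoate | COC(=O)[C@H](CC/C(C)=C/I)C/C=C(/C)CC[C@H]1O[C@]1(C)CCO[Si](C)(C)C(C)(C)C
F9 | step 12 | (3R,5Z)-8-[(2R,3R)-3-[2-(tert-butyldimethylsilyloxy)ethyl]-3-methyloxiran-2-yl]-3-[(E)-4-iodo-3-methylbut-3-en-1-yl]-2,6-dimethyloct-5-en-2-yl acetate | CC(=O)OC(C)(C)[C@H](CC/C(C)=C/I)C/C=C(/C)CC[C@H]1O[C@]1(C)CCO[Si](C)(C)C(C)(C)C
F10 | step 10 | (3R,5Z,9E)-3-[(E)-4-iodo-3-methylbut-3-en-1-yl]-2,6,10-trimethyldodeca-5,9,11-trien-2-ol | CC(C)(O)[C@H](CC/C(C)=C/I)C/C=C(/C)CC/C=C(\C)C=C
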